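The route grows the benzo ring of the flavone half (C4a''–C8a'') around a carbon–carbon bond to ring B that is already in place, so no two hindered arenes have to be coupled. That ring is a phloroglucinol. Its oxygens sit on C5'', C7'' and C8a'', mutually meta, and ring B occupies C6'', flanked by O5'' and O7''. A 3-alkoxycyclobutenone and an aryl siloxyalkyne together carry this pattern. Heating them forms C6''–C7'' and C5''–C4a'', closes the ring and delivers three differently masked oxygens in one operation. The precursors are 3-(4-methoxybenzyloxy)cyclobutenone and a triisopropylsilyl ynol ether bearing benzyl-protected, acetal-masked ring B. Pyrone and (2S)-flavanone follow.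

Key step: step 5

Locants and abbreviations: unprimed = chromanone of the flavanone half, ' = ring B, '' = chromenone of the flavone half, ''' = its 2-aryl ring. Bn = benzyl, PMB = 4-methoxybenzyl, TIPS = triisopropylsilyl. ArB = 2-(benzyloxy)-5-(5,5-dimethyl-1,3-dioxan-2-yl)phenyl. Fl = 5,7-bis(benzyloxy)-2-[4-(benzyloxy)phenyl]-4-oxo-4H-chromen-6-yl.

Design remark: the aldehyde mask is an acetal of a 4-alkoxybenzaldehyde, which quinone oxidants and Lewis acids both attack. PMB is therefore never removed oxidatively, C4a'' is acylated through an aryllithium, and PMB and acetal are released together by one Brønsted-acid step.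

Assumption: the quinidine-derived thiourea of step 14 is taken to give the 2S product; if the sense of induction is the opposite, its quinine-derived pseudoenantiomer is used and nothing else changes.

Step 1
Reactants: 1 methyl 5-formyl-2-hydroxybenzoate
Product: 2 methyl 2-(benzyloxy)-5-formylbenzoate
Conditions: BnBr, K2CO3, DMF, 50 °C
Reagents that add atoms: benzyl bromide, BrCc1ccccc1
Why: Williamson etherification of a phenoxide acidified by the formyl and ester groups, with benzyl chosen because it survives the later bases, organolithiums and trifluoroacetic acid yet falls in the final hydrogenolysis.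

Step 2
Reactants: 2 methyl 2-(benzyloxy)-5-formylbenzoate
Product: 3 methyl 2-(benzyloxy)-5-(5,5-dimethyl-1,3-dioxan-2-yl)benzoate
Conditions: 2,2-dimethylpropane-1,3-diol, pyridinium 4-toluenesulfonate (cat.), toluene, reflux, Dean–Stark trap
Reagents that add atoms: 2,2-dimethylpropane-1,3-diol, OCC(C)(C)CO
Why: Acid-catalysed acetalisation with azeotropic water removal masks the aldehyde against organolithiums, and the six-membered cyclic acetal tolerates silica gel and a warm phenol far better than an acyclic acetal of this electron-rich benzaldehyde.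

Step 3
Reactants: 3 methyl 2-(benzyloxy)-5-(5,5-dimethyl-1,3-dioxan-2-yl)benzoate
Product: 5 (ArB-ethynyloxy)triisopropylsilane (ArB–C≡C–OTIPS), via lithium ynolate 4 (not isolated)
Conditions: CH2Br2, lithium 2,2,6,6-tetramethylpiperidide, THF, −78 °C; n-BuLi, −78 → 0 °C; i-Pr3SiCl, −78 °C → rt; aq NaHCO3 work-up
Reagents that add atoms: dibromomethane, BrCBr; chlorotriisopropylsilane, CC(C)[Si](Cl)(C(C)C)C(C)C
Why: Kowalski ester homologation stopped at the ynolate stage, in which acylation of dibromomethyllithium and bromine–lithium exchange trigger 1,2-aryl migration to 4, and the bulky silyl chloride silylates on oxygen without activating the acetal as a silyl triflate could.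

Step 4
Reactants: 6 3-ethoxycyclobut-2-en-1-one
Product: 7 3-(4-methoxybenzyloxy)cyclobut-2-en-1-one
Conditions: 4-methoxybenzyl alcohol, pyridinium 4-toluenesulfonate (10 mol %), 5 Å molecular sieves, toluene, 40 °C
Reagents that add atoms: 4-methoxybenzyl alcohol, COc1ccc(CO)cc1
Why: Acid-catalysed transetherification of a vinylogous ester by addition–elimination at C3, driven by sequestering ethanol and run well below the temperature at which the four-membered ring opens.

Step 5
Reactants: 5 ArB–C≡C–OTIPS; 7 3-(4-methoxybenzyloxy)cyclobut-2-en-1-one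
Product: 12 2-ArB-5-(4-methoxybenzyloxy)-3-(triisopropylsilyloxy)phenol, via vinylketene 8 (not isolated), via vinylcyclobutenone 9 (not isolated), via dienylketene 10 (not isolated), via cyclohexadienone 11 (not isolated)
Conditions: toluene, 80 → 110 °C, argon, 7 (1.2 equiv) added in portions
Reagents that add atoms: none
Why: Danheiser benzannulation: four-electron opening of 7 breaks its C1–C4 bond and gives vinylketene 8, which adds [2+2] to the ynol ether to give 9, a second four-electron opening gives dienylketene 10, and six-electron electrocyclisation to 11 followed by tautomerisation gives phenol 12. The closest known reaction type is this same annulation of 3-alkyl- or 3-arylcyclobutenones with triisopropylsiloxyalkynes to resorcinol monosilyl ethers, and every such case passes through a 3-siloxycyclobutenone that opens thermally, which supports the opening of the 3-alkoxy compound 7. The one new ring, the flavone benzo ring, is closed by the disrotatory electrocyclisation, which rejoins the former C1 and C4 of 7 as C7''–C8'', so the net new skeletal bonds are C6''–C7'' and C5''–C4a''. No lasting stereocentre is formed, and the transient one in 9 is erased on ring opening. The selectivity needed is the orientation of the [2+2] step: the oxygen-polarised alkyne is nucleophilic at its aryl-bearing carbon, which attacks the electrophilic ketene carbonyl carbon, so ring B ends between the free hydroxyl and the silyl ether and para to the PMB ether. Adding 7 in portions keeps the ketene concentration low, so the alkyne outcompetes ketene self-reaction and acylation of the hindered product phenol.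

Step 6
Reactants: 12 2-ArB-5-(4-methoxybenzyloxy)-3-(triisopropylsilyloxy)phenol
Product: 13 1,3-bis(benzyloxy)-2-ArB-5-(4-methoxybenzyloxy)benzene
Conditions: BnBr, CsF, K2CO3, DMF, rt → 50 °C
Reagents that add atoms: benzyl bromide, BrCc1ccccc1
Why: Fluoride desilylation and double Williamson etherification in one pot turn both oxygens flanking ring B into benzyl ethers, which makes the two remaining C–H positions of the new ring equivalent.

Step 7
Reactants: 13 1,3-bis(benzyloxy)-2-ArB-5-(4-methoxybenzyloxy)benzene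
Product: 14 1,3-bis(benzyloxy)-2-ArB-4-bromo-5-(4-methoxybenzyloxy)benzene
Conditions: NBS (1.0 equiv), MeCN–CH2Cl2, −20 → 0 °C, dark
Reagents that add atoms: N-bromosuccinimide, O=C1CCC(=O)N1Br
Why: Electrophilic aromatic bromination goes to the trialkoxy ring, by far the most electron-rich arene present, and either of its equivalent C–H positions gives the same monobromide, marking C4a''.

Step 8
Reactants: 15 1-(benzyloxy)-4-ethynylbenzene
Product: 17 3-[4-(benzyloxy)phenyl]-N-methoxy-N-methylprop-2-ynamide, via lithium acetylide 16 (not isolated)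
Conditions: n-BuLi, THF, −78 °C; ClC(O)N(OMe)Me, −78 → 0 °C
Reagents that add atoms: N-methoxy-N-methylcarbamoyl chloride, CON(C)C(=O)Cl
Why: Acylation of a lithium acetylide by a carbamoyl chloride gives the alkynyl Weinreb amide, and chelation by the N-methoxy group prevents a second addition.

Step 9
Reactants: 14 1,3-bis(benzyloxy)-2-ArB-4-bromo-5-(4-methoxybenzyloxy)benzene; 17 3-[4-(benzyloxy)phenyl]-N-methoxy-N-methylprop-2-ynamide
Product: 19 1-[2,4-bis(benzyloxy)-3-ArB-6-(4-methoxybenzyloxy)phenyl]-3-[4-(benzyloxy)phenyl]prop-2-yn-1-one, via aryllithium 18 (not isolated)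
Conditions: n-BuLi, THF, −78 °C; 17, −78 → −20 °C; sat. aq NH4Cl
Reagents that add atoms: none
Why: Bromine–lithium exchange at −78 °C outruns benzylic deprotonation, and the Weinreb ketone synthesis stops cleanly at the ketone stage, so C4a'' is acylated under basic, Lewis-acid-free conditions that spare the acetal and every benzylic ether.

Step 10
Reactants: 19 1-[2,4-bis(benzyloxy)-3-ArB-6-(4-methoxybenzyloxy)phenyl]-3-[4-(benzyloxy)phenyl]prop-2-yn-1-one
Product: 22 4-(benzyloxy)-3-Fl-benzaldehyde, via hydroxy ynone 20 (not isolated), via flavone acetal 21 (not isolated)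
Conditions: CF3CO2H–CH2Cl2 (1:4), anisole, 0 °C → rt; then H2O, rt
Reagents that add atoms: water, O
Why: In this Brønsted-acid cascade the PMB ether, the only phenol ether here that ionises in trifluoroacetic acid, is lost to anisole by Friedel–Crafts capture, the freed C8a'' hydroxyl of 20 adds 6-endo-dig to the protonated ynone (acid-promoted cyclisation of an o-hydroxyaryl ynone, which avoids the 5-exo mode seen under base) to give 21, and water then hydrolyses the acetal, so only the 6''-aryl flavone can form.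

Step 11
Reactants: 23 1-(2,4-dihydroxy-6-methoxyphenyl)ethan-1-one
Product: 24 1-[4-(benzyloxy)-2-hydroxy-6-methoxyphenyl]ethan-1-one
Conditions: BnBr (1.0 equiv), K2CO3, acetone, reflux
Reagents that add atoms: benzyl bromide, BrCc1ccccc1
Why: Regioselective Williamson etherification, because the 2-hydroxyl is held in a hydrogen bond to the ketone and one equivalent of benzyl bromide reacts at the free, more acidic 4-hydroxyl.

Step 12
Reactants: 24 1-[4-(benzyloxy)-2-hydroxy-6-methoxyphenyl]ethan-1-one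
Product: 25 tert-butyl 3-[4-(benzyloxy)-2-hydroxy-6-methoxyphenyl]-3-oxopropanoate
Conditions: LiN(SiMe3)2 (3.2 equiv), THF, −78 °C; Boc2O, −78 → 0 °C; 1 M HCl, 0 °C
Reagents that add atoms: di-tert-butyl dicarbonate, CC(C)(C)OC(=O)OC(=O)OC(C)(C)C
Why: Claisen-type C-acylation of the doubly deprotonated hydroxy ketone by Boc2O, in which any acylation on the phenol oxygen is corrected by a Baker–Venkataraman-type O-to-C shift under the excess base, while the bulky ester and low temperature hold back lactonisation.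

Step 13
Reactants: 22 4-(benzyloxy)-3-Fl-benzaldehyde; 25 tert-butyl 3-[4-(benzyloxy)-2-hydroxy-6-methoxyphenyl]-3-oxopropanoate
Product: 26 tert-butyl 2-[4-(benzyloxy)-2-hydroxy-6-methoxybenzoyl]-3-[4-(benzyloxy)-3-Fl-phenyl]prop-2-enoate (alkene geometry not assigned)
Conditions: piperidine, AcOH (cat. each), 4 Å molecular sieves, toluene, rt
Reagents that add atoms: none
Why: Amine–acid catalysed Knoevenagel condensation of the doubly activated methylene with the non-enolisable aldehyde, kept at room temperature so that the free phenol does not yet add to the new acceptor.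

Step 14
Reactants: 26 tert-butyl 2-[4-(benzyloxy)-2-hydroxy-6-methoxybenzoyl]-3-[4-(benzyloxy)-3-Fl-phenyl]prop-2-enoate
Product: 28 (2S)-7-(benzyloxy)-2-[4-(benzyloxy)-3-Fl-phenyl]-5-methoxychroman-4-one, via flavanone ester 27 (not isolated)
Conditions: N-[3,5-bis(trifluoromethyl)phenyl]-N'-[(9R)-6'-methoxycinchonan-9-yl]thiourea (10 mol %), toluene, −25 °C; then TsOH·H2O, 80 °C
Reagents that add atoms: none
Why: Catalytic asymmetric intramolecular oxa-Michael addition, in which the thiourea binds the β-keto ester while the quinuclidine nitrogen activates the phenol so that oxygen reaches one face of the alkylidene and sets C2 as S in 27, after which acid-induced loss of isobutene and carbon dioxide removes the C3 substituent without touching C2.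

Step 15
Reactants: 28 (2S)-7-(benzyloxy)-2-[4-(benzyloxy)-3-Fl-phenyl]-5-methoxychroman-4-one
Product: 29 (2S)-2-{3-[5,7-dihydroxy-2-(4-hydroxyphenyl)-4-oxo-4H-chromen-6-yl]-4-hydroxyphenyl}-7-hydroxy-5-methoxychroman-4-one (CNP0332590.1)
Conditions: H2 (1 atm), 10% Pd/C, THF–MeOH, rt
Reagents that add atoms: none
Why: Catalytic hydrogenolysis of the five aryl benzyl ethers under neutral conditions avoids the acid- or base-induced ring opening that would racemise C2, and the C2''=C3'' bond and both carbonyl groups are inert at ambient pressure.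

Compound list
1 | methyl 5-formyl-2-hydroxybenzoate | COC(=O)c1cc(C=O)ccc1O | starting material
2 | methyl 2-(benzyloxy)-5-formylbenzoate | COC(=O)c1cc(C=O)ccc1OCc1ccccc1 | intermediate
3 | methyl 2-(benzyloxy)-5-(5,5-dimethyl-1,3-dioxan-2-yl)benzoate | COC(=O)c1cc(C2OCC(C)(C)CO2)ccc1OCc1ccccc1 | intermediate
4 | lithium 2-ArB-ethynolate | [Li]OC#Cc1cc(C2OCC(C)(C)CO2)ccc1OCc1ccccc1 | intermediate
5 | (ArB-ethynyloxy)triisopropylsilane | CC(C)[Si](OC#Cc1cc(C2OCC(C)(C)CO2)ccc1OCc1ccccc1)(C(C)C)C(C)C | intermediate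
6 | 3-ethoxycyclobut-2-en-1-one | CCOC1=CC(=O)C1 | starting material
7 | 3-(4-methoxybenzyloxy)cyclobut-2-en-1-one | COc1ccc(COC2=CC(=O)C2)cc1 | intermediate
8 | 3-(4-methoxybenzyloxy)buta-1,3-dien-1-one | C=C(OCc1ccc(OC)cc1)C=C=O | intermediate
9 | 2-ArB-4-[1-(4-methoxybenzyloxy)ethenyl]-3-(triisopropylsilyloxy)cyclobut-2-en-1-one (racemic) | O=C1C(c2cc(C3OCC(C)(C)CO3)ccc2OCc2ccccc2)=C(O[Si](C(C)C)(C(C)C)C(C)C)C1C(=C)OCc1ccc(OC)cc1 | intermediate
10 | 2-ArB-5-(4-methoxybenzyloxy)-3-(triisopropylsilyloxy)hexa-1,3,5-trien-1-one (ketene and vinyl termini cis) | O=C=C(c1cc(C2OCC(C)(C)CO2)ccc1OCc1ccccc1)/C(O[Si](C(C)C)(C(C)C)C(C)C)=C\C(=C)OCc1ccc(OC)cc1 | intermediate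
11 | 2-ArB-5-(4-methoxybenzyloxy)-3-(triisopropylsilyloxy)cyclohexa-2,4-dien-1-one | O=C1CC(OCc2ccc(OC)cc2)=CC(O[Si](C(C)C)(C(C)C)C(C)C)=C1c1cc(C2OCC(C)(C)CO2)ccc1OCc1ccccc1 | intermediate
12 | 2-ArB-5-(4-methoxybenzyloxy)-3-(triisopropylsilyloxy)phenol | COc1ccc(COc2cc(O)c(-c3cc(C4OCC(C)(C)CO4)ccc3OCc3ccccc3)c(O[Si](C(C)C)(C(C)C)C(C)C)c2)cc1 | intermediate
13 | 1,3-bis(benzyloxy)-2-ArB-5-(4-methoxybenzyloxy)benzene | COc1ccc(COc2cc(OCc3ccccc3)c(-c3cc(C4OCC(C)(C)CO4)ccc3OCc3ccccc3)c(OCc3ccccc3)c2)cc1 | intermediate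
14 | 1,3-bis(benzyloxy)-2-ArB-4-bromo-5-(4-methoxybenzyloxy)benzene | COc1ccc(COc2cc(OCc3ccccc3)c(-c3cc(C4OCC(C)(C)CO4)ccc3OCc3ccccc3)c(OCc3ccccc3)c2Br)cc1 | intermediate
15 | 1-(benzyloxy)-4-ethynylbenzene | C#Cc1ccc(OCc2ccccc2)cc1 | starting material
16 | lithium [4-(benzyloxy)phenyl]acetylide | [Li]C#Cc1ccc(OCc2ccccc2)cc1 | intermediate
17 | 3-[4-(benzyloxy)phenyl]-N-methoxy-N-methylprop-2-ynamide | CON(C)C(=O)C#Cc1ccc(OCc2ccccc2)cc1 | intermediate
18 | [2,4-bis(benzyloxy)-3-ArB-6-(4-methoxybenzyloxy)phenyl]lithium | COc1ccc(COc2cc(OCc3ccccc3)c(-c3cc(C4OCC(C)(C)CO4)ccc3OCc3ccccc3)c(OCc3ccccc3)c2[Li])cc1 | intermediate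
19 | 1-[2,4-bis(benzyloxy)-3-ArB-6-(4-methoxybenzyloxy)phenyl]-3-[4-(benzyloxy)phenyl]prop-2-yn-1-one | COc1ccc(COc2cc(OCc3ccccc3)c(-c3cc(C4OCC(C)(C)CO4)ccc3OCc3ccccc3)c(OCc3ccccc3)c2C(=O)C#Cc2ccc(OCc3ccccc3)cc2)cc1 | intermediate
20 | 1-[2,4-bis(benzyloxy)-3-ArB-6-hydroxyphenyl]-3-[4-(benzyloxy)phenyl]prop-2-yn-1-one | Oc1cc(OCc2ccccc2)c(-c2cc(C3OCC(C)(C)CO3)ccc2OCc2ccccc2)c(OCc2ccccc2)c1C(=O)C#Cc1ccc(OCc2ccccc2)cc1 | intermediate
21 | 5,7-bis(benzyloxy)-6-ArB-2-[4-(benzyloxy)phenyl]-4H-chromen-4-one | O=c1cc(-c2ccc(OCc3ccccc3)cc2)oc2cc(OCc3ccccc3)c(-c3cc(C4OCC(C)(C)CO4)ccc3OCc3ccccc3)c(OCc3ccccc3)c12 | intermediate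
22 | 4-(benzyloxy)-3-Fl-benzaldehyde | O=Cc1ccc(OCc2ccccc2)c(-c2c(OCc3ccccc3)cc3oc(-c4ccc(OCc5ccccc5)cc4)cc(=O)c3c2OCc2ccccc2)c1 | intermediate
23 | 1-(2,4-dihydroxy-6-methoxyphenyl)ethan-1-one | CC(=O)c1c(O)cc(O)cc1OC | starting material
24 | 1-[4-(benzyloxy)-2-hydroxy-6-methoxyphenyl]ethan-1-one | CC(=O)c1c(O)cc(OCc2ccccc2)cc1OC | intermediate
25 | tert-butyl 3-[4-(benzyloxy)-2-hydroxy-6-methoxyphenyl]-3-oxopropanoate | CC(C)(C)OC(=O)CC(=O)c1c(O)cc(OCc2ccccc2)cc1OC | intermediate
26 | tert-butyl 2-[4-(benzyloxy)-2-hydroxy-6-methoxybenzoyl]-3-[4-(benzyloxy)-3-Fl-phenyl]prop-2-enoate (geometry not assigned) | COc1cc(OCc2ccccc2)cc(O)c1C(=O)C(C(=O)OC(C)(C)C)=Cc1ccc(OCc2ccccc2)c(-c2c(OCc3ccccc3)cc3oc(-c4ccc(OCc5ccccc5)cc4)cc(=O)c3c2OCc2ccccc2)c1 | intermediate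
27 | tert-butyl (2S)-7-(benzyloxy)-2-[4-(benzyloxy)-3-Fl-phenyl]-5-methoxy-4-oxochromane-3-carboxylate (C3 epimerisable, not assigned) | COc1cc(OCc2ccccc2)cc2c1C(=O)C(C(=O)OC(C)(C)C)[C@@H](c1ccc(OCc3ccccc3)c(-c3c(OCc4ccccc4)cc4oc(-c5ccc(OCc6ccccc6)cc5)cc(=O)c4c3OCc3ccccc3)c1)O2 | intermediate
28 | (2S)-7-(benzyloxy)-2-[4-(benzyloxy)-3-Fl-phenyl]-5-methoxychroman-4-one | COc1cc(OCc2ccccc2)cc2c1C(=O)C[C@@H](c1ccc(OCc3ccccc3)c(-c3c(OCc4ccccc4)cc4oc(-c5ccc(OCc6ccccc6)cc5)cc(=O)c4c3OCc3ccccc3)c1)O2 | intermediate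
29 | (2S)-2-{3-[5,7-dihydroxy-2-(4-hydroxyphenyl)-4-oxo-4H-chromen-6-yl]-4-hydroxyphenyl}-7-hydroxy-5-methoxychroman-4-one | COc1cc(O)cc2c1C(=O)C[C@@H](c1ccc(O)c(-c3c(O)cc4oc(-c5ccc(O)cc5)cc(=O)c4c3O)c1)O2 | target

Total step count: 15. Longest linear sequence: 11 steps (1, 2, 3, 5, 6, 7, 9, 10, 13, 14, 15).

Steps most likely to fail

Step 5. The donor-stabilised cyclobutenone may open more slowly than it decomposes. The ketene may also be lost to self-reaction or to acylation of the product phenol. The ortho-substituted aryl group may slow the [2+2] step. The fallback sets out from siloxyalkyne 5 and comes back at vinylcyclobutenone 9, which is then isolated, and so at 12. It makes ketene 8 without any strained ring: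
- Commercial methyl (E)-3-methoxybut-2-enoate is exchanged with 4-methoxybenzyl alcohol under pyridinium 4-toluenesulfonate catalysis to methyl (E)-3-(4-methoxybenzyloxy)but-2-enoate F1.
- LiOH saponification gives (E)-3-(4-methoxybenzyloxy)but-2-enoic acid F2.
- 1-Chloro-N,N,2-trimethylprop-1-en-1-amine converts this under neutral conditions into (E)-3-(4-methoxybenzyloxy)but-2-enoyl chloride F3.
- Slow addition of F3 to 5 and Et3N in CH2Cl2 at 0 °C to rt causes 1,4-dehydrochlorination to 8, which is trapped in situ by [2+2] cycloaddition.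
- Purified 9 is then heated alone in toluene, so no ketene remains to acylate the phenol.

Step 14. Uncatalysed cyclisation of the electron-rich phenol during or after the Knoevenagel step would lower facial selectivity. Reversible acid-induced ring opening during the hot decarboxylation, helped by the 4'-alkoxy group, could erode the configuration at C2. The fallback sets out from aldehyde 22 and acetophenone 24 and comes back at 28:
- Claisen–Schmidt condensation (KOH, EtOH–THF, rt) gives (E)-1-[4-(benzyloxy)-2-hydroxy-6-methoxyphenyl]-3-[4-(benzyloxy)-3-Fl-phenyl]prop-2-en-1-one F4.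
- NaOAc in refluxing EtOH closes it to racemic 7-(benzyloxy)-2-[4-(benzyloxy)-3-Fl-phenyl]-5-methoxychroman-4-one F5.
- Kinetic resolution follows by Noyori–Ikariya asymmetric transfer hydrogenation with RuCl(p-cymene)[(R,R)-TsNCHPhCHPhNH2] and HCO2H–Et3N, stopped near half conversion.
- This should reduce the 2R ketone to (2R,4R)-7-(benzyloxy)-2-[4-(benzyloxy)-3-Fl-phenyl]-5-methoxychroman-4-ol F6 and leave 28, which is separated by chromatography.

Step 4. The exchange may stall at equilibrium. The strained vinylogous ester may suffer hydrolysis or ring-cleaving alcoholysis, and the benzylic alcohol may self-condense under acid. The fallback sets out from 6 and comes back at 7. Cold dilute aqueous HCl hydrolyses 6 to cyclobutane-1,3-dione F7, a strong vinylogous acid in its enol form. This is O-alkylated irreversibly by a Mitsunobu reaction with 4-methoxybenzyl alcohol, PPh3 and diisopropyl azodicarboxylate in THF at 0 °C.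

Further compounds
F1 | step 5 | methyl (E)-3-(4-methoxybenzyloxy)but-2-enoate | COC(=O)/C=C(\C)OCc1ccc(OC)cc1
F2 | step 5 | (E)-3-(4-methoxybenzyloxy)but-2-enoic acid | OC(=O)/C=C(\C)OCc1ccc(OC)cc1
F3 | step 5 | (E)-3-(4-methoxybenzyloxy)but-2-enoyl chloride | ClC(=O)/C=C(\C)OCc1ccc(OC)cc1
F4 | step 14 | (E)-1-[4-(benzyloxy)-2-hydroxy-6-methoxyphenyl]-3-[4-(benzyloxy)-3-Fl-phenyl]prop-2-en-1-one | COc1cc(OCc2ccccc2)cc(O)c1C(=O)/C=C/c1ccc(OCc2ccccc2)c(-c2c(OCc3ccccc3)cc3oc(-c4ccc(OCc5ccccc5)cc4)cc(=O)c3c2OCc2ccccc2)c1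
F5 | step 14 | racemic 7-(benzyloxy)-2-[4-(benzyloxy)-3-Fl-phenyl]-5-methoxychroman-4-one | COc1cc(OCc2ccccc2)cc2c1C(=O)CC(c1ccc(OCc3ccccc3)c(-c3c(OCc4ccccc4)cc4oc(-c5ccc(OCc6ccccc6)cc5)cc(=O)c4c3OCc3ccccc3)c1)O2
F6 | step 14 | (2R,4R)-7-(benzyloxy)-2-[4-(benzyloxy)-3-Fl-phenyl]-5-methoxychroman-4-ol | COc1cc(OCc2ccccc2)cc2c1[C@H](O)C[C@H](c1ccc(OCc3ccccc3)c(-c3c(OCc4ccccc4)cc4oc(-c5ccc(OCc6ccccc6)cc5)cc(=O)c4c3OCc3ccccc3)c1)O2
F7 | step 4 | cyclobutane-1,3-dione | O=C1CC(=O)C1
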